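Assumption: (R)-SEGPHOS is taken to deliver the aryl group to the same face of coumarin 7 as it does with simple coumarins, which corresponds to the R configuration at C4 of 8 and at the methine of 21; if the sense were reversed, (S)-SEGPHOS would be used and nothing else would change.

## Analysis of the target

Compound 21 is a flavonol, a 4H-chromen-4-one. Ring A is a trioxygenated benzene ring with free hydroxyls at C5 and C7, ring C carries the C3 hydroxyl and the C4 carbonyl, and ring B at C2 is a 4-hydroxy-3-methoxyphenyl group. C8 of ring A bears a 1-arylethyl group whose aryl part is 4-hydroxy-3,5-dimethoxyphenyl (syringyl), so the molecule is a 1,1-diarylethane grafted onto a flavonol core. The doubly benzylic methine is the only stereocentre and is R (C8 > syringyl carbon > CH3 > H). There is no second stereo-element to relay from, so its absolute configuration must come from a catalyst or reagent. The sensitive groups are the five acidic hydroxyls (the free flavonol is air-sensitive in base), three aryl methyl ethers that must survive the final deprotection, and the diarylmethine on a very electron-rich ring, which strong acid can cleave by ipso protonation as long as ring A is not acylated. The methyl ethers rule out Lewis-acidic ether cleavage at the end and point to benzyl protection with hydrogenolysis. The main difficulty is regiochemical: in an acylated ring A the two oxygens ortho to the acyl group are nearly equivalent, and closing ring C through the wrong one gives the 6-substituted isomer. The plan rests on the C2–C3 bond of ring C and on O1, the ring A oxygen flanked by C8 and C4a. If only that oxygen carries the ring B acyl group, an O-to-C acyl shift onto the carbon α to the C4 ketone builds C2–C3 and leaves O1 as the single oxygen able to close the ring.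

## Retrosynthetic reasoning

21 to 20. All five hydroxyls are carried as benzyl ethers and the five O–CH2Ph bonds are cut last, by hydrogenolysis. This spares the three methyl ethers, the pyranone and the stereocentre, and keeps every earlier intermediate free of acidic OH groups.

20 to 18. The O1–C2 bond of ring C is cut, giving the open 2-hydroxyaryl 1,3-diketone 18. The forward reaction is an acid-catalysed addition of the phenol to the aroyl carbonyl followed by dehydration. Because O5 and O7 are benzylated in 18, only O1 can close the ring, so only the 8-substituted chromone can result.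

18 to 17. The C2–C3 bond is cut, which is the key disconnection. In 17 the ring B acyl group sits as an ester on O1 and the α-benzyloxy ketone sits on C4a. The forward reaction is an intramolecular O-to-C acyl shift. The cut is made here because it brings the C3 oxygen in at the correct oxidation level, so no late oxidation is needed, and because it turns a question of O-acylation (only one phenol is free) into the C8 regiochemistry of the chromone.

17 to 14 and 15. The ester C–O bond is cut. Ketone 14 has exactly one free hydroxyl, and acid 15 is activated as chloride 16 in the flask. The forward reaction only has to acylate a hindered, chelated phenol.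

14 to 13, and 13 to 11 and 12. The bond between ring A and the ketone carbon is cut. The acyl group is first placed on the phenol oxygen of 11 (ester 13) and then moved to the one remaining ortho carbon under Lewis acid catalysis. The chelated ortho-hydroxy ketone is favoured over the para position, which is flanked by two benzyloxy groups. The ketone is introduced only at this stage because it would not survive the hydride reduction and decarbonylation that precede it, and because the free phenol of 11 is the handle that directs it.

11 to 9 to 8. The methyl group of 11 is what remains of C3 of chroman-2-one 8 after C2 is removed. The lactone ring serves two purposes: it provides the acceptor for the asymmetric arylation and it tags O1 against O5 and O7. A direct decarboxylation is not workable, since the free phenol recloses onto any activated acid and a radical route passes through a 2,2-diarylethyl radical that can undergo 1,2-aryl shift. The carbon is therefore taken out by reduction to lactol 9 and decarbonylation of its open form 10, which releases the phenol under neutral conditions.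

8 to 7 and 5. The C4–aryl bond is cut. The forward reaction is an enantioselective conjugate arylation of coumarin 7 with boronic acid 5 under a rhodium catalyst bearing an axially chiral bisphosphine. This step sets the only stereocentre.

7 to 6, and 5 to 2 to 1. The benzyl ethers are cut back to the commercial phenols 6 and 1. The boron of 5 is introduced through aryllithium 3 and borate 4 from bromide 2.

## Alternatives that were turned down

Alternative 1: Ring A is taken apart around the carbon that carries the stereocentre. Phenol A1, (R)-5-(benzyloxy)-2-[1-(4-benzyloxy-3,5-dimethoxyphenyl)ethyl]-3-[tri(propan-2-yl)silyloxy]phenol, would come from 3-(benzyloxy)cyclobut-2-en-1-one A2 and the enantioenriched siloxyalkyne A3, (R)-{[3-(4-benzyloxy-3,5-dimethoxyphenyl)but-1-yn-1-yl]oxy}tri(propan-2-yl)silane, by a Danheiser benzannulation.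
- Forward key step: heating opens A2 to a vinylketene, which adds [2+2] to the ynol ether of A3. The resulting vinylcyclobutenone opens (four electrons) to a dienylketene, which closes (six electrons) and tautomerises to A1.
- For: the annulation regiochemistry follows from the polarity of the ynol ether, so the free hydroxyl appears next to the carbon bearing the stereocentre and the other two oxygens carry different groups. The neutral, thermal conditions should not touch a stereocentre already in place.
- Against: the stereocentre must be built beforehand in A3. The usual access to siloxyalkynes is ynolate homologation of an ester under strongly basic conditions, here an α-arylpropanoate whose acidic α-hydrogen is the stereocentre, so racemisation is a real threat. A2 is not a stock chemical. A1 still has two free ring positions, so the later C-acylation faces the same ortho-selectivity question as 11, and a silyl-to-benzyl exchange is added.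
- Comparison: on differentiating the ring A oxygens this alternative is at least as strong (three different groups instead of two). The chosen strategy gets the one differentiation that matters, O1 against O5 and O7, from a lactone oxygen at no cost, sets the stereocentre by catalysis on a stable substrate and reaches the phenol stage in fewer steps. Ring C would still have to be made afterwards, so the annulation adds risk without removing any.

Alternative 2: The methine–syringyl bond is cut and the stereocentre becomes the centre of the plan. Chromanone A4, (R)-5,7-bis(benzyloxy)-4-(4-benzyloxy-3,5-dimethoxyphenyl)chroman-2-one, identical with 8, arises from the partners 7 and 5 by conjugate arylation with Rh(acac)(C2H4)2 and SEGPHOS.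
- Forward key step: the aryl–rhodium species inserts the C3=C4 bond of the coumarin from one face and the rhodium enolate is protonated. No ring is formed.
- For: the reaction class is well established for coumarins with high enantioselectivity, the catalyst components are stock items, and the lactone oxygen of A4 marks the future O1.
- Against: as a governing idea it says nothing about ring C. The conventional continuation, a 2'-hydroxychalcone and its Algar–Flynn–Oyamada oxidation, tends to divert chalcones with a 6'-alkoxy group towards aurones and brings the C3 oxygen in by a late oxidation. The step is also exposed to the neighbouring 5-benzyloxy group and to the low electrophilicity of a 5,7-dioxygenated coumarin, so a plan that stakes everything on it carries its main risk at the start.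
- Comparison: on the stereocentre the two plans are equal, because the chosen route uses this very transformation as a supporting step, and the step count up to phenol 11 is the same. What the chosen strategy adds is a ring C assembly in which the C3 oxygen arrives at the right oxidation level and the C8 regiochemistry is locked by the position of an ester.

Alternative 3: The C–CH3 bond of the stereocentre is cut. Phenol A5, (R)-4-{1-[4,6-bis(benzyloxy)-2-(methoxymethoxy)phenyl]ethyl}-2,6-dimethoxyphenol, would be formed by enantioselective 1,6-addition of methyl to the para-quinone methide A6, 4-{[4,6-bis(benzyloxy)-2-(methoxymethoxy)phenyl]methylidene}-2,6-dimethoxycyclohexa-2,5-dien-1-one.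
- Forward key step: Zn(CH3)2 with Cu(OTf)2 and a chiral phosphoramidite transfers methyl to the exocyclic carbon, and rearomatisation of the syringyl ring drives the addition. No ring closes.
- For: it is convergent, the diaryl skeleton comes from an aldehyde and a phenol, and the methoxymethyl group tags the future O1. No carbon has to be excised afterwards, so on atom economy it is stronger than the lactone route, which discards C2 of the coumarin.
- Against: A6 lacks the bulky 2,6-substituents that make para-quinone methides isolable, so oligomerisation and hydration compete. Its exocyclic aryl group is di-ortho-oxygenated and twisted, leaving only aryl against hydrogen to tell the faces apart, and methyl transfer to such an electron-rich acceptor has little precedent to lean on. After A5 the free syringyl phenol must be benzylated and the methoxymethyl group removed by acid from a diarylmethane whose ring A invites ipso protonation and C–C cleavage.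
- Comparison: the chosen strategy offers a stereocentre-forming reaction of an established class on a bench-stable coumarin and unmasks the O1 phenol under neutral conditions. It pays for this with two extra steps for the carbon excision.

Key step: step 10

## Route

Step 1
Reactants: 1 4-bromo-2,6-dimethoxyphenol
Product: 2 2-(benzyloxy)-5-bromo-1,3-dimethoxybenzene
Conditions: BnBr, K2CO3, DMF, 60 °C
Reagents that add atoms: benzyl bromide, BrCc1ccccc1
Why: Williamson etherification of the phenoxide; the benzyl ether masks the future syringyl hydroxyl and should last until the final hydrogenolysis.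

Step 2
Reactants: 2 2-(benzyloxy)-5-bromo-1,3-dimethoxybenzene
Product: 5 [4-(benzyloxy)-3,5-dimethoxyphenyl]boronic acid, via aryllithium 3 (not isolated), via lithium aryltriisopropoxyborate 4 (not isolated)
Conditions: n-BuLi, THF, −78 °C; B(OiPr)3, −78 °C to rt; 1 M HCl
Reagents that add atoms: triisopropyl borate, CC(C)OB(OC(C)C)OC(C)C; water, O
Why: Lithiation–borylation: bromine–lithium exchange at −78 °C is faster than any attack on the benzyl ether, the aryllithium is trapped by the borate, and the ate complex is hydrolysed to the boronic acid on acidification.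

Step 3
Reactants: 6 5,7-dihydroxycoumarin
Product: 7 5,7-bis(benzyloxy)-2H-chromen-2-one
Conditions: BnBr (2.4 equiv), K2CO3, DMF, 60 °C
Reagents that add atoms: benzyl bromide, BrCc1ccccc1
Why: Double Williamson etherification; the benzyl ethers keep the coumarin a neutral Michael acceptor and mark O5 and O7 as the oxygens that stay blocked to the end.

Step 4
Reactants: 7 5,7-bis(benzyloxy)-2H-chromen-2-one; 5 [4-(benzyloxy)-3,5-dimethoxyphenyl]boronic acid
Product: 8 (4R)-5,7-bis(benzyloxy)-4-[4-(benzyloxy)-3,5-dimethoxyphenyl]-3,4-dihydro-2H-chromen-2-one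
Conditions: Rh(acac)(C2H4)2 (3 mol%), (R)-SEGPHOS (3.3 mol%), 5 (5 equiv, in portions), dioxane/H2O 10:1, 60 °C
Reagents that add atoms: none
Why: Rhodium-catalysed asymmetric 1,4-addition of an arylboronic acid to a coumarin (Hayashi–Miyaura type): transmetallation to an aryl complex of monovalent rhodium, face-selective insertion of C3=C4 and protonolysis of the rhodium enolate by water. The chiral bisphosphine controls the face of insertion and should set C4 as R; the excess of 5 offsets protodeboronation.

Step 5
Reactants: 8 (4R)-5,7-bis(benzyloxy)-4-[4-(benzyloxy)-3,5-dimethoxyphenyl]-3,4-dihydro-2H-chromen-2-one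
Product: 9 (4R)-5,7-bis(benzyloxy)-4-[4-(benzyloxy)-3,5-dimethoxyphenyl]-3,4-dihydro-2H-chromen-2-ol (both C2 epimers)
Conditions: i-Bu2AlH (1.1 equiv), CH2Cl2, −78 °C; MeOH, then aq. potassium sodium tartrate
Reagents that add atoms: none
Why: Partial reduction of an aryl lactone: at −78 °C the aluminium hemiacetal is stable and gives the lactol on work-up; the stereocentre is not involved.

Step 6
Reactants: 9 (4R)-5,7-bis(benzyloxy)-4-[4-(benzyloxy)-3,5-dimethoxyphenyl]-3,4-dihydro-2H-chromen-2-ol
Product: 11 3,5-bis(benzyloxy)-2-[(1R)-1-[4-(benzyloxy)-3,5-dimethoxyphenyl]ethyl]phenol, via ring-opened hydroxy aldehyde 10 (not isolated)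
Conditions: [Rh(dppp)2]Cl (5 mol%), diglyme, 160 °C, N2 sweep
Reagents that add atoms: none
Why: Rhodium-catalysed decarbonylation of an aldehyde (Tsuji–Wilkinson type) acting on the open form 10 of the lactol: insertion of monovalent rhodium into the formyl C–H bond, loss of CO from the acyl complex and C–H reductive elimination turn CH2–CHO into CH3 and set the phenol free. The stereocentre is not part of any bond made or broken and should be retained.

Step 7
Reactants: 11 3,5-bis(benzyloxy)-2-[(1R)-1-[4-(benzyloxy)-3,5-dimethoxyphenyl]ethyl]phenol; 12 2-(benzyloxy)acetyl chloride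
Product: 13 3,5-bis(benzyloxy)-2-[(1R)-1-[4-(benzyloxy)-3,5-dimethoxyphenyl]ethyl]phenyl 2-(benzyloxy)acetate
Conditions: Et3N, DMAP (5 mol%), CH2Cl2, 0 °C to rt
Reagents that add atoms: none
Why: DMAP-catalysed O-acylation of the single free phenol with an acid chloride; it places the acyl group on the oxygen next to the carbon it must reach.

Step 8
Reactants: 13 3,5-bis(benzyloxy)-2-[(1R)-1-[4-(benzyloxy)-3,5-dimethoxyphenyl]ethyl]phenyl 2-(benzyloxy)acetate
Product: 14 2-(benzyloxy)-1-{4,6-bis(benzyloxy)-3-[(1R)-1-[4-(benzyloxy)-3,5-dimethoxyphenyl]ethyl]-2-hydroxyphenyl}ethan-1-one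
Conditions: Sc(OTf)3 (10 mol%), toluene, 70 °C
Reagents that add atoms: none
Why: Lewis acid-catalysed Fries rearrangement: the activated ester passes its acyl group to the only free carbon ortho to the oxygen, where the product is held as the chelated ortho-hydroxy ketone, whereas the para carbon is flanked by two benzyloxy groups. A triflate salt without nucleophilic halide is used so that the benzyl ethers are not cleaved, and ring A is deactivated as soon as it is acylated, which shields the diarylmethine from acid.

Step 9
Reactants: 14 2-(benzyloxy)-1-{4,6-bis(benzyloxy)-3-[(1R)-1-[4-(benzyloxy)-3,5-dimethoxyphenyl]ethyl]-2-hydroxyphenyl}ethan-1-one; 15 4-(benzyloxy)-3-methoxybenzoic acid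
Product: 17 3,5-bis(benzyloxy)-2-[2-(benzyloxy)acetyl]-6-[(1R)-1-[4-(benzyloxy)-3,5-dimethoxyphenyl]ethyl]phenyl 4-(benzyloxy)-3-methoxybenzoate, via 4-(benzyloxy)-3-methoxybenzoyl chloride 16 (not isolated)
Conditions: 15, (COCl)2, DMF (cat.), CH2Cl2, 0 °C to rt, evaporate; then 14, Et3N, DMAP (0.3 equiv), CH2Cl2, rt to 40 °C
Reagents that add atoms: none
Why: Acid chloride formation followed by DMAP-catalysed esterification; the chelated, hindered phenol is the only free hydroxyl, so the aroyl group can only go onto the future O1.

Step 10
Reactants: 17 3,5-bis(benzyloxy)-2-[2-(benzyloxy)acetyl]-6-[(1R)-1-[4-(benzyloxy)-3,5-dimethoxyphenyl]ethyl]phenyl 4-(benzyloxy)-3-methoxybenzoate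
Product: 18 2-(benzyloxy)-1-{4,6-bis(benzyloxy)-3-[(1R)-1-[4-(benzyloxy)-3,5-dimethoxyphenyl]ethyl]-2-hydroxyphenyl}-3-[4-(benzyloxy)-3-methoxyphenyl]propane-1,3-dione (C2 epimers and enol forms)
Conditions: LiN(SiMe3)2 (3 equiv), THF, −20 °C to rt; then cold 1 M HCl
Reagents that add atoms: none
Why: LiN(SiMe3)2 removes a proton from the CH2 group between the ketone and the benzyloxy oxygen, the only enolisable position of 17. The lithium enolate attacks the carbonyl of the aroyl ester on the neighbouring ring oxygen through a six-membered transition state, and collapse of the tetrahedral intermediate expels the ring A phenoxide and leaves the new C2–C3 bond. The closest known reaction type is the Baker–Venkataraman rearrangement of 2-aroyloxy-ω-alkoxyacetophenones, an intramolecular Claisen condensation. The 1,3-diketone is deprotonated at once by the excess base, and this doubly stabilised enolate is the thermodynamic sink that makes the transfer irreversible. No ring is closed here; the chain of ring C is only assembled and O1 is set free for the next step. No stereocentre of the target is formed: the methine between the two carbonyls of 18 is configurationally labile and becomes trigonal in step 11, and the R benzylic centre carries no hydrogen acidic enough for the amide base. The selectivity needed is acyl transfer to the α-carbon instead of ester cleavage or transfer to another oxygen; it is secured by the non-nucleophilic base, by the ester sitting on the one oxygen ortho to the ketone, and by the benzyl groups on O5 and O7. Because the aroyl group was placed on the only free phenol, the 8-substituted regiochemistry of the chromone is already decided when this bond forms.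

Step 11
Reactants: 18 2-(benzyloxy)-1-{4,6-bis(benzyloxy)-3-[(1R)-1-[4-(benzyloxy)-3,5-dimethoxyphenyl]ethyl]-2-hydroxyphenyl}-3-[4-(benzyloxy)-3-methoxyphenyl]propane-1,3-dione
Product: 20 3,5,7-tris(benzyloxy)-2-[4-(benzyloxy)-3-methoxyphenyl]-8-[(1R)-1-[4-(benzyloxy)-3,5-dimethoxyphenyl]ethyl]-4H-chromen-4-one, via 2-hydroxyflavanone hemiketal 19 (not isolated)
Conditions: p-TsOH·H2O (0.2 equiv), toluene, 80 °C
Reagents that add atoms: none
Why: Acid-catalysed cyclodehydration: the phenol adds to the aroyl carbonyl to give the six-membered hemiketal, and loss of water gives the 4-pyranone. Only O1 is free, so only the 8-substituted chromone can form, and the acylated ring A is no longer electron-rich enough for acid to attack the diarylmethine.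

Step 12
Reactants: 20 3,5,7-tris(benzyloxy)-2-[4-(benzyloxy)-3-methoxyphenyl]-8-[(1R)-1-[4-(benzyloxy)-3,5-dimethoxyphenyl]ethyl]-4H-chromen-4-one
Product: 21 3,5,7-trihydroxy-2-(4-hydroxy-3-methoxyphenyl)-8-[(1R)-1-(4-hydroxy-3,5-dimethoxyphenyl)ethyl]-4H-chromen-4-one
Conditions: H2 (1 atm), Pd(OH)2 on carbon, THF/MeOH 1:1, rt
Reagents that add atoms: none
Why: Heterogeneous hydrogenolysis of the five benzyl ethers; the methyl ethers, the pyranone and the C–C bonds at the stereocentre are inert under these conditions, and the reaction is stopped at full debenzylation to avoid reduction of the C2=C3 bond.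

## Compound list

1 | 4-bromo-2,6-dimethoxyphenol | COc1cc(Br)cc(OC)c1O | starting material
2 | 2-(benzyloxy)-5-bromo-1,3-dimethoxybenzene | COc1cc(Br)cc(OC)c1OCc1ccccc1 | intermediate
3 | [4-(benzyloxy)-3,5-dimethoxyphenyl]lithium | [Li]c1cc(OC)c(OCc2ccccc2)c(OC)c1 | intermediate
4 | lithium [4-(benzyloxy)-3,5-dimethoxyphenyl]tri(propan-2-yloxy)borate | [Li+].CC(C)O[B-](OC(C)C)(OC(C)C)c1cc(OC)c(OCc2ccccc2)c(OC)c1 | intermediate
5 | [4-(benzyloxy)-3,5-dimethoxyphenyl]boronic acid | COc1cc(B(O)O)cc(OC)c1OCc1ccccc1 | intermediate
6 | 5,7-dihydroxycoumarin (5,7-dihydroxy-2H-chromen-2-one) | O=c1ccc2c(O)cc(O)cc2o1 | starting material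
7 | 5,7-bis(benzyloxy)-2H-chromen-2-one | O=c1ccc2c(OCc3ccccc3)cc(OCc3ccccc3)cc2o1 | intermediate
8 | (4R)-5,7-bis(benzyloxy)-4-[4-(benzyloxy)-3,5-dimethoxyphenyl]-3,4-dihydro-2H-chromen-2-one | O=C1C[C@H](c2cc(OC)c(OCc3ccccc3)c(OC)c2)c2c(OCc3ccccc3)cc(OCc3ccccc3)cc2O1 | intermediate
9 | (4R)-5,7-bis(benzyloxy)-4-[4-(benzyloxy)-3,5-dimethoxyphenyl]-3,4-dihydro-2H-chromen-2-ol, both C2 epimers | OC1C[C@H](c2cc(OC)c(OCc3ccccc3)c(OC)c2)c2c(OCc3ccccc3)cc(OCc3ccccc3)cc2O1 | intermediate
10 | (3R)-3-[2,4-bis(benzyloxy)-6-hydroxyphenyl]-3-[4-(benzyloxy)-3,5-dimethoxyphenyl]propanal | O=CC[C@H](c1cc(OC)c(OCc2ccccc2)c(OC)c1)c1c(OCc2ccccc2)cc(OCc2ccccc2)cc1O | intermediate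
11 | 3,5-bis(benzyloxy)-2-[(1R)-1-[4-(benzyloxy)-3,5-dimethoxyphenyl]ethyl]phenol | C[C@H](c1cc(OC)c(OCc2ccccc2)c(OC)c1)c1c(OCc2ccccc2)cc(OCc2ccccc2)cc1O | intermediate
12 | 2-(benzyloxy)acetyl chloride | O=C(Cl)COCc1ccccc1 | starting material
13 | 3,5-bis(benzyloxy)-2-[(1R)-1-[4-(benzyloxy)-3,5-dimethoxyphenyl]ethyl]phenyl 2-(benzyloxy)acetate | C[C@H](c1cc(OC)c(OCc2ccccc2)c(OC)c1)c1c(OCc2ccccc2)cc(OCc2ccccc2)cc1OC(=O)COCc1ccccc1 | intermediate
14 | 2-(benzyloxy)-1-{4,6-bis(benzyloxy)-3-[(1R)-1-[4-(benzyloxy)-3,5-dimethoxyphenyl]ethyl]-2-hydroxyphenyl}ethan-1-one | O=C(COCc1ccccc1)c1c(OCc2ccccc2)cc(OCc2ccccc2)c([C@H](C)c2cc(OC)c(OCc3ccccc3)c(OC)c2)c1O | intermediate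
15 | 4-(benzyloxy)-3-methoxybenzoic acid (O-benzylvanillic acid) | COc1cc(C(=O)O)ccc1OCc1ccccc1 | starting material
16 | 4-(benzyloxy)-3-methoxybenzoyl chloride | COc1cc(C(Cl)=O)ccc1OCc1ccccc1 | intermediate
17 | 3,5-bis(benzyloxy)-2-[2-(benzyloxy)acetyl]-6-[(1R)-1-[4-(benzyloxy)-3,5-dimethoxyphenyl]ethyl]phenyl 4-(benzyloxy)-3-methoxybenzoate | O=C(COCc1ccccc1)c1c(OCc2ccccc2)cc(OCc2ccccc2)c([C@H](C)c2cc(OC)c(OCc3ccccc3)c(OC)c2)c1OC(=O)c1ccc(OCc2ccccc2)c(OC)c1 | intermediate
18 | 2-(benzyloxy)-1-{4,6-bis(benzyloxy)-3-[(1R)-1-[4-(benzyloxy)-3,5-dimethoxyphenyl]ethyl]-2-hydroxyphenyl}-3-[4-(benzyloxy)-3-methoxyphenyl]propane-1,3-dione, C2 of the dione unassigned and labile | O=C(c1c(OCc2ccccc2)cc(OCc2ccccc2)c([C@H](C)c2cc(OC)c(OCc3ccccc3)c(OC)c2)c1O)C(OCc1ccccc1)C(=O)c1ccc(OCc2ccccc2)c(OC)c1 | intermediate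
19 | 3,5,7-tris(benzyloxy)-2-[4-(benzyloxy)-3-methoxyphenyl]-8-[(1R)-1-[4-(benzyloxy)-3,5-dimethoxyphenyl]ethyl]-2-hydroxy-2,3-dihydro-4H-chromen-4-one, C2 and C3 unassigned | O=C1c2c(OCc3ccccc3)cc(OCc3ccccc3)c([C@H](C)c3cc(OC)c(OCc4ccccc4)c(OC)c3)c2OC(O)(c2ccc(OCc3ccccc3)c(OC)c2)C1OCc1ccccc1 | intermediate
20 | 3,5,7-tris(benzyloxy)-2-[4-(benzyloxy)-3-methoxyphenyl]-8-[(1R)-1-[4-(benzyloxy)-3,5-dimethoxyphenyl]ethyl]-4H-chromen-4-one | COc1cc(-c2oc3c([C@H](C)c4cc(OC)c(OCc5ccccc5)c(OC)c4)c(OCc4ccccc4)cc(OCc4ccccc4)c3c(=O)c2OCc2ccccc2)ccc1OCc1ccccc1 | intermediate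
21 | 3,5,7-trihydroxy-2-(4-hydroxy-3-methoxyphenyl)-8-[(1R)-1-(4-hydroxy-3,5-dimethoxyphenyl)ethyl]-4H-chromen-4-one (CNP0261887.1) | COc1cc(-c2oc3c([C@H](C)c4cc(OC)c(O)c(OC)c4)c(O)cc(O)c3c(=O)c2O)ccc1O | target

## Step count and least certain steps

Total step count: 12. Longest linear sequence: 11 steps (steps 1, 2 and 4 to 12, from 1).

Step 10 (key step). The most likely failure is loss of the aroyl group by external attack on the hindered aryl ester, or slow acyl transfer because the di-ortho-substituted ketone and ester are twisted away from each other; either would return 14. Fallback: the same C2–C3 bond is made intermolecularly. Setting out from 14, the dianion (phenoxide and ketone enolate, excess LiN(SiMe3)2, THF, −78 °C) is treated with acid chloride 16. C-aroylation of the enolate, or O-aroylation followed by acyl shift in the same flask, should lead to 18, where the route is rejoined. No new compound appears.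

Step 8. The acyl group may leave as an α-alkoxy acylium ion that loses CO, benzyl groups may migrate or be cleaved by the Lewis acid, the acyl group may go to the para carbon, or acid may break the diarylmethine bond while ring A is still electron-rich. Fallback: the carbonyl carbon is brought in under basic, templated conditions and the chain is completed afterwards. Setting out from 11, magnesium-mediated ortho-formylation (MgCl2, Et3N, paraformaldehyde, MeCN, reflux; Casnati–Skattebøl) should give only 4,6-bis(benzyloxy)-3-[(1R)-1-[4-(benzyloxy)-3,5-dimethoxyphenyl]ethyl]-2-hydroxybenzaldehyde F1, because formaldehyde is delivered inside the magnesium phenoxide. Addition of (benzyloxy)methyllithium (from Bu3SnCH2OBn and n-BuLi, excess, THF, −78 °C) gives 3,5-bis(benzyloxy)-2-[2-(benzyloxy)-1-hydroxyethyl]-6-[(1R)-1-[4-(benzyloxy)-3,5-dimethoxyphenyl]ethyl]phenol F2, and oxidation of its benzylic alcohol with MnO2 returns to 14.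

Step 4. Insertion of the hindered, electron-rich C3=C4 bond may be slow, so that protodeboronation consumes 5, and the 5-benzyloxy group may disturb the binding of the coumarin and lower the facial selectivity. Fallback: the stereocentre is set by hydrogenation instead of arylation.
- Setting out from 2, aryllithium 3 (n-BuLi, THF, −78 °C) is transmetallated with CeCl3 to suppress enolisation and added to the sodium phenoxide of commercial 1-[2,4-bis(benzyloxy)-6-hydroxyphenyl]ethan-1-one F3. This gives the tertiary alcohol 3,5-bis(benzyloxy)-2-{1-[4-(benzyloxy)-3,5-dimethoxyphenyl]-1-hydroxyethyl}phenol F4.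
- Pyridinium p-toluenesulfonate in toluene dehydrates F4 to 3,5-bis(benzyloxy)-2-{1-[4-(benzyloxy)-3,5-dimethoxyphenyl]ethenyl}phenol F5.
- Hydroxyl-directed asymmetric hydrogenation of F5 with a cationic complex of monovalent rhodium ([Rh(nbd)2]BF4 with a chiral ferrocenyl bisphosphine, H2, MeOH), the ligand enantiomer being chosen for the R product, should give 11 directly. Steps 3 to 6 are bypassed.

Step 6. The lactol may stay closed and react slowly at the metal, and the alkyl–rhodium hydride may undergo β-hydride elimination, which would mean olefin formation and, if reversible, erosion of enantiomeric purity. Fallback: the carbon is removed as CO2 by a radical chain instead of as CO at a metal.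
- Setting out from 8, LiOH (THF/H2O) opens the lactone to (3R)-3-[2,4-bis(benzyloxy)-6-hydroxyphenyl]-3-[4-(benzyloxy)-3,5-dimethoxyphenyl]propanoic acid F6, kept as its dilithium salt so that it cannot reclose.
- Exhaustive silylation (t-BuMe2SiCl, imidazole, DMF) gives tert-butyl(dimethyl)silyl (3R)-3-[2,4-bis(benzyloxy)-6-{[tert-butyl(dimethyl)silyl]oxy}phenyl]-3-[4-(benzyloxy)-3,5-dimethoxyphenyl]propanoate F7.
- K2CO3 in MeOH/H2O cleaves the silyl ester alone and leaves (3R)-3-[2,4-bis(benzyloxy)-6-{[tert-butyl(dimethyl)silyl]oxy}phenyl]-3-[4-(benzyloxy)-3,5-dimethoxyphenyl]propanoic acid F8.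
- Coupling with N-hydroxypyridine-2-thione (EDC, CH2Cl2, dark) gives the Barton ester 2-sulfanylidenepyridin-1(2H)-yl (3R)-3-[2,4-bis(benzyloxy)-6-{[tert-butyl(dimethyl)silyl]oxy}phenyl]-3-[4-(benzyloxy)-3,5-dimethoxyphenyl]propanoate F9.
- Irradiation with visible light in the presence of a large excess of t-BuSH should give, by decarboxylation and fast hydrogen transfer, {3,5-bis(benzyloxy)-2-[(1R)-1-[4-(benzyloxy)-3,5-dimethoxyphenyl]ethyl]phenoxy}(tert-butyl)dimethylsilane F10. The thiol concentration must be high enough to outrun a 1,2-aryl shift of the primary radical.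
- Bu4NF in THF then returns to 11.

## Further compounds

F0 | step 10 | none | none
F1 | step 8 | 4,6-bis(benzyloxy)-3-[(1R)-1-[4-(benzyloxy)-3,5-dimethoxyphenyl]ethyl]-2-hydroxybenzaldehyde | O=Cc1c(OCc2ccccc2)cc(OCc2ccccc2)c([C@H](C)c2cc(OC)c(OCc3ccccc3)c(OC)c2)c1O
F2 | step 8 | 3,5-bis(benzyloxy)-2-[2-(benzyloxy)-1-hydroxyethyl]-6-[(1R)-1-[4-(benzyloxy)-3,5-dimethoxyphenyl]ethyl]phenol, carbinol epimers | OC(COCc1ccccc1)c1c(OCc2ccccc2)cc(OCc2ccccc2)c([C@H](C)c2cc(OC)c(OCc3ccccc3)c(OC)c2)c1O
F3 | step 4 | 1-[2,4-bis(benzyloxy)-6-hydroxyphenyl]ethan-1-one | CC(=O)c1c(O)cc(OCc2ccccc2)cc1OCc1ccccc1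
F4 | step 4 | 3,5-bis(benzyloxy)-2-{1-[4-(benzyloxy)-3,5-dimethoxyphenyl]-1-hydroxyethyl}phenol, racemic | CC(O)(c1cc(OC)c(OCc2ccccc2)c(OC)c1)c1c(OCc2ccccc2)cc(OCc2ccccc2)cc1O
F5 | step 4 | 3,5-bis(benzyloxy)-2-{1-[4-(benzyloxy)-3,5-dimethoxyphenyl]ethenyl}phenol | C=C(c1cc(OC)c(OCc2ccccc2)c(OC)c1)c1c(OCc2ccccc2)cc(OCc2ccccc2)cc1O
F6 | step 6 | (3R)-3-[2,4-bis(benzyloxy)-6-hydroxyphenyl]-3-[4-(benzyloxy)-3,5-dimethoxyphenyl]propanoic acid | O=C(O)C[C@H](c1cc(OC)c(OCc2ccccc2)c(OC)c1)c1c(OCc2ccccc2)cc(OCc2ccccc2)cc1O
F7 | step 6 | tert-butyl(dimethyl)silyl (3R)-3-[2,4-bis(benzyloxy)-6-{[tert-butyl(dimethyl)silyl]oxy}phenyl]-3-[4-(benzyloxy)-3,5-dimethoxyphenyl]propanoate | CC(C)(C)[Si](C)(C)OC(=O)C[C@H](c1cc(OC)c(OCc2ccccc2)c(OC)c1)c1c(OCc2ccccc2)cc(OCc2ccccc2)cc1O[Si](C)(C)C(C)(C)C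
F8 | step 6 | (3R)-3-[2,4-bis(benzyloxy)-6-{[tert-butyl(dimethyl)silyl]oxy}phenyl]-3-[4-(benzyloxy)-3,5-dimethoxyphenyl]propanoic acid | O=C(O)C[C@H](c1cc(OC)c(OCc2ccccc2)c(OC)c1)c1c(OCc2ccccc2)cc(OCc2ccccc2)cc1O[Si](C)(C)C(C)(C)C
F9 | step 6 | 2-sulfanylidenepyridin-1(2H)-yl (3R)-3-[2,4-bis(benzyloxy)-6-{[tert-butyl(dimethyl)silyl]oxy}phenyl]-3-[4-(benzyloxy)-3,5-dimethoxyphenyl]propanoate | S=C1C=CC=CN1OC(=O)C[C@H](c1cc(OC)c(OCc2ccccc2)c(OC)c1)c1c(OCc2ccccc2)cc(OCc2ccccc2)cc1O[Si](C)(C)C(C)(C)C
F10 | step 6 | {3,5-bis(benzyloxy)-2-[(1R)-1-[4-(benzyloxy)-3,5-dimethoxyphenyl]ethyl]phenoxy}(tert-butyl)dimethylsilane | C[C@H](c1cc(OC)c(OCc2ccccc2)c(OC)c1)c1c(OCc2ccccc2)cc(OCc2ccccc2)cc1O[Si](C)(C)C(C)(C)C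
A1 | alternative 1 | (R)-5-(benzyloxy)-2-[1-(4-benzyloxy-3,5-dimethoxyphenyl)ethyl]-3-[tri(propan-2-yl)silyloxy]phenol | Oc1cc(OCc2ccccc2)cc(O[Si](C(C)C)(C(C)C)C(C)C)c1[C@H](C)c1cc(OC)c(OCc2ccccc2)c(OC)c1
A2 | alternative 1 | 3-(benzyloxy)cyclobut-2-en-1-one | O=C1C=C(OCc2ccccc2)C1
A3 | alternative 1 | (R)-{[3-(4-benzyloxy-3,5-dimethoxyphenyl)but-1-yn-1-yl]oxy}tri(propan-2-yl)silane | C[C@@H](C#CO[Si](C(C)C)(C(C)C)C(C)C)c1cc(OC)c(OCc2ccccc2)c(OC)c1
A4 | alternative 2 | (R)-5,7-bis(benzyloxy)-4-(4-benzyloxy-3,5-dimethoxyphenyl)chroman-2-one | O=C1C[C@H](c2cc(OC)c(OCc3ccccc3)c(OC)c2)c2c(OCc3ccccc3)cc(OCc3ccccc3)cc2O1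
A5 | alternative 3 | (R)-4-{1-[4,6-bis(benzyloxy)-2-(methoxymethoxy)phenyl]ethyl}-2,6-dimethoxyphenol | COCOc1cc(OCc2ccccc2)cc(OCc2ccccc2)c1[C@H](C)c1cc(OC)c(O)c(OC)c1
A6 | alternative 3 | 4-{[4,6-bis(benzyloxy)-2-(methoxymethoxy)phenyl]methylidene}-2,6-dimethoxycyclohexa-2,5-dien-1-one | COCOc1cc(OCc2ccccc2)cc(OCc2ccccc2)c1C=C1C=C(OC)C(=O)C(OC)=C1
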